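**Retrosynthetic overview**

- Rings: A = 3,5-dihydroxyphenyl, B = 2-hydroxy-3-methoxyphenyl ring carrying the stereocentre and the styryl group, C = 4-hydroxy-3-methoxyphenyl, D = 2,4-dihydroxyphenyl.
- Target ⇐ BCl3 debenzylation of a tetra-O-benzyl ether. Its ArCH2 group comes from reductive loss of a phthalimido group through a ring D quinone methide, and the stilbene from a Horner–Wadsworth–Emmons reaction on a ring B aldehyde.
- The CH–ring D bond ⇐ visible-light nickel/iridium decarboxylative arylation of a β,β-diaryl N-phthaloyl α-amino acid with a protected 4-bromoresorcinol (photochemical key C–C bond).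
- The triarylethane stereocentre ⇐ two successive Pd-catalysed β-C(sp3)–H arylations of N-phthaloyl-L-alanine (ring B iodide first, ring C iodide second). The bought α-centre fixes the new centre through a trans-palladacycle and is then erased: the alanine methyl carbon becomes the stereocentre, the α-carbon becomes the CH2, CO2H is replaced by ring D and N is removed.
- No ring is built. Rings A–D are bought as 3,5-bis(benzyloxy)benzyl bromide, 5-iodovanillin, 4-iodo-2-methoxyphenol and 4-bromoresorcinol and are attached in the order B, C, D, A.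

Assumption: the stereocentre in the given SMILES is read as (S) (CIP order ring B > ring C > CH2 > H).

**Route**

Step 1
Reactants: 1 5-iodovanillin (4-hydroxy-3-iodo-5-methoxybenzaldehyde)
Product: 2 4-(benzyloxy)-3-iodo-5-methoxybenzaldehyde
Conditions: BnBr (1.2 equiv), K2CO3, DMF, 60 °C
Reagents that add atoms: benzyl bromide, BrCc1ccccc1
Why: Williamson ether synthesis on the acidic vanillin-type phenoxide; the aryl iodide and the aldehyde are inert to K2CO3.

Step 2
Reactants: 3 4-iodo-2-methoxyphenol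
Product: 4 1-(benzyloxy)-4-iodo-2-methoxybenzene
Conditions: BnBr (1.2 equiv), K2CO3, DMF, 50 °C
Reagents that add atoms: benzyl bromide, BrCc1ccccc1
Why: Williamson ether synthesis of an unhindered phenol.

Step 3
Reactants: 5 4-bromoresorcinol (4-bromobenzene-1,3-diol)
Product: 6 1-bromo-2,4-bis(methoxymethoxy)benzene
Conditions: MOMCl (2.5 equiv), iPr2NEt (3 equiv), CH2Cl2, 0 °C → rt
Reagents that add atoms: chloromethyl methyl ether, COCCl
Why: MOM ether formation on both phenols; the small acetal ortho to bromine does not hinder the later nickel coupling and is removable without touching benzyl ethers.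

Step 4
Reactants: 7 3,5-bis(benzyloxy)benzyl bromide
Product: 8 diethyl [3,5-bis(benzyloxy)benzyl]phosphonate
Conditions: P(OEt)3 (neat), 130 °C
Reagents that add atoms: triethyl phosphite, CCOP(OCC)OCC
Why: Michaelis–Arbuzov reaction of a primary benzylic bromide.

Step 5
Reactants: 9 N-phthaloyl-L-alanine; 2 4-(benzyloxy)-3-iodo-5-methoxybenzaldehyde
Product: 10 (2S)-3-[2-(benzyloxy)-5-formyl-3-methoxyphenyl]-2-(1,3-dioxoisoindolin-2-yl)propanoic acid
Conditions: Pd(OAc)2 (10 mol %), 2-picoline (20 mol %), AgOAc (2 equiv), (CF3)2CHOH, 100 °C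
Reagents that add atoms: none
Why: Carboxylate-directed Pd-catalysed β-C(sp3)–H arylation of the alanine methyl group (known for this free acid with aryl iodides), in which the hindered ortho-alkoxy iodide stops at mono-arylation and the bought α-centre is not touched.

Step 6
Reactants: 10 (2S)-3-[2-(benzyloxy)-5-formyl-3-methoxyphenyl]-2-(1,3-dioxoisoindolin-2-yl)propanoic acid; 4 1-(benzyloxy)-4-iodo-2-methoxybenzene
Product: 11 (2S,3S)-3-[2-(benzyloxy)-5-formyl-3-methoxyphenyl]-3-[4-(benzyloxy)-3-methoxyphenyl]-2-(1,3-dioxoisoindolin-2-yl)propanoic acid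
Conditions: Pd(OAc)2 (10 mol %), 2,6-lutidine (20 mol %), AgOAc (2 equiv), (CF3)2CHOH, 90 °C
Reagents that add atoms: none
Why: Proposed new method: native-carboxylate-directed, pyridine-ligand-enabled arylation of the benzylic β-methylene C–H of a free N-phthaloyl β-arylalanine, in which carboxylate-bound divalent palladium cleaves the benzylic C–H by concerted metalation–deprotonation to give the five-membered palladacycle with ring B trans to the α-phthalimido group, and oxidative addition of 4 to tetravalent palladium followed by C–C reductive elimination with retention sets C3 as (S) under control of the bought α-centre; the closest known reactions are the 8-aminoquinoline- and N-methoxyamide-directed anti-selective β-arylations of phenylalanine derivatives and the carboxylate-directed β-methyl arylation used in step 5.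

Step 7
Reactants: 11 (2S,3S)-3-[2-(benzyloxy)-5-formyl-3-methoxyphenyl]-3-[4-(benzyloxy)-3-methoxyphenyl]-2-(1,3-dioxoisoindolin-2-yl)propanoic acid; 6 1-bromo-2,4-bis(methoxymethoxy)benzene
Product: 12 2-{(2S)-2-[2-(benzyloxy)-5-formyl-3-methoxyphenyl]-2-[4-(benzyloxy)-3-methoxyphenyl]-1-[2,4-bis(methoxymethoxy)phenyl]ethyl}isoindoline-1,3-dione (both C1 epimers)
Conditions: [Ir{dF(CF3)ppy}2(dtbbpy)]PF6 (2 mol %), NiCl2(dme) (10 mol %), dtbbpy (15 mol %), Cs2CO3 (1.5 equiv), DMF, 450 nm LEDs, 25 °C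
Reagents that add atoms: none
Why: Nickel/iridium metallaphotoredox decarboxylative arylation, in which the excited photocatalyst oxidises the caesium carboxylate, loss of CO2 gives an α-phthalimido radical that the aryl–nickel species from 6 captures, and reductive elimination forms the CH–ring D bond; the stereocentre β to the radical is not involved and the new N-bearing carbon (both epimers) is levelled to CH2 in step 9.

Step 8
Reactants: 12 2-{(2S)-2-[2-(benzyloxy)-5-formyl-3-methoxyphenyl]-2-[4-(benzyloxy)-3-methoxyphenyl]-1-[2,4-bis(methoxymethoxy)phenyl]ethyl}isoindoline-1,3-dione; 8 diethyl [3,5-bis(benzyloxy)benzyl]phosphonate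
Product: 13 2-{(2S)-2-[2-(benzyloxy)-5-{(E)-2-[3,5-bis(benzyloxy)phenyl]ethenyl}-3-methoxyphenyl]-2-[4-(benzyloxy)-3-methoxyphenyl]-1-[2,4-bis(methoxymethoxy)phenyl]ethyl}isoindoline-1,3-dione
Conditions: NaH (1.3 equiv), THF, 0 °C → rt (8 deprotonated first, then 12 added)
Reagents that add atoms: none
Why: Horner–Wadsworth–Emmons olefination of the aryl aldehyde with the benzylphosphonate anion gives the (E)-stilbene and leaves the imide, the acetals and the stereocentre untouched.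

Step 9
Reactants: 13 2-{(2S)-2-[2-(benzyloxy)-5-{(E)-2-[3,5-bis(benzyloxy)phenyl]ethenyl}-3-methoxyphenyl]-2-[4-(benzyloxy)-3-methoxyphenyl]-1-[2,4-bis(methoxymethoxy)phenyl]ethyl}isoindoline-1,3-dione
Product: 16 4-{(2S)-2-[2-(benzyloxy)-5-{(E)-2-[3,5-bis(benzyloxy)phenyl]ethenyl}-3-methoxyphenyl]-2-[4-(benzyloxy)-3-methoxyphenyl]ethyl}benzene-1,3-diol, via free resorcinol phthalimide 14 (not isolated), via para-quinone methide 15 (not isolated)
Conditions: PPTS (30 mol %), MeOH/THF, 55 °C; then NaBH4 (8 equiv), Et3N (3 equiv), EtOH/THF, 0 → 40 °C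
Reagents that add atoms: none
Why: PPTS-catalysed acetal methanolysis frees the ring D phenols, whose phenoxide expels phthalimide (E1cB) to a quinone methide that NaBH4 reduces by conjugate hydride addition (quinone-methide-mediated reductive C–N cleavage, as in borohydride reductions of hydroxybenzyl Mannich bases), so both C1 epimers converge on the CH2 compound and no bond to the stereocentre is broken.

Step 10
Reactants: 16 4-{(2S)-2-[2-(benzyloxy)-5-{(E)-2-[3,5-bis(benzyloxy)phenyl]ethenyl}-3-methoxyphenyl]-2-[4-(benzyloxy)-3-methoxyphenyl]ethyl}benzene-1,3-diol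
Product: 17 4-[(2S)-2-{5-[(E)-2-(3,5-dihydroxyphenyl)ethenyl]-2-hydroxy-3-methoxyphenyl}-2-(4-hydroxy-3-methoxyphenyl)ethyl]benzene-1,3-diol (CNP0254096.1)
Conditions: BCl3 (1 M in CH2Cl2, 10 equiv), C6HMe5 (12 equiv), CH2Cl2, −78 °C; MeOH quench
Reagents that add atoms: none
Why: Lewis-acid debenzylation with pentamethylbenzene as non-basic benzyl-cation scavenger at −78 °C cleaves the four benzyl ethers but not the aryl methyl ethers, the stilbene or the benzylic C–H stereocentre.

**Compound list**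

1 | 5-iodovanillin | COc1cc(C=O)cc(I)c1O | starting material
2 | 4-(benzyloxy)-3-iodo-5-methoxybenzaldehyde | COc1cc(C=O)cc(I)c1OCc1ccccc1 | intermediate
3 | 4-iodo-2-methoxyphenol | COc1cc(I)ccc1O | starting material
4 | 1-(benzyloxy)-4-iodo-2-methoxybenzene | COc1cc(I)ccc1OCc1ccccc1 | intermediate
5 | 4-bromoresorcinol | Oc1ccc(Br)c(O)c1 | starting material
6 | 1-bromo-2,4-bis(methoxymethoxy)benzene | COCOc1ccc(Br)c(OCOC)c1 | intermediate
7 | 3,5-bis(benzyloxy)benzyl bromide | BrCc1cc(OCc2ccccc2)cc(OCc2ccccc2)c1 | starting material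
8 | diethyl [3,5-bis(benzyloxy)benzyl]phosphonate | CCOP(=O)(Cc1cc(OCc2ccccc2)cc(OCc2ccccc2)c1)OCC | intermediate
9 | N-phthaloyl-L-alanine | C[C@H](N1C(=O)c2ccccc2C1=O)C(=O)O | starting material
10 | (2S)-3-[2-(benzyloxy)-5-formyl-3-methoxyphenyl]-2-(1,3-dioxoisoindolin-2-yl)propanoic acid | O=C(O)[C@H](Cc1cc(C=O)cc(OC)c1OCc1ccccc1)N1C(=O)c2ccccc2C1=O | intermediate
11 | (2S,3S)-3-[2-(benzyloxy)-5-formyl-3-methoxyphenyl]-3-[4-(benzyloxy)-3-methoxyphenyl]-2-(1,3-dioxoisoindolin-2-yl)propanoic acid | O=C(O)[C@@H](N1C(=O)c2ccccc2C1=O)[C@@H](c1ccc(OCc2ccccc2)c(OC)c1)c1cc(C=O)cc(OC)c1OCc1ccccc1 | intermediate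
12 | 2-{(2S)-2-[2-(benzyloxy)-5-formyl-3-methoxyphenyl]-2-[4-(benzyloxy)-3-methoxyphenyl]-1-[2,4-bis(methoxymethoxy)phenyl]ethyl}isoindoline-1,3-dione (both C1 epimers) | O=C1c2ccccc2C(=O)N1C(c1ccc(OCOC)cc1OCOC)[C@@H](c1ccc(OCc2ccccc2)c(OC)c1)c1cc(C=O)cc(OC)c1OCc1ccccc1 | intermediate
13 | 2-{(2S)-2-[2-(benzyloxy)-5-{(E)-2-[3,5-bis(benzyloxy)phenyl]ethenyl}-3-methoxyphenyl]-2-[4-(benzyloxy)-3-methoxyphenyl]-1-[2,4-bis(methoxymethoxy)phenyl]ethyl}isoindoline-1,3-dione (both C1 epimers) | O=C1c2ccccc2C(=O)N1C(c1ccc(OCOC)cc1OCOC)[C@@H](c1ccc(OCc2ccccc2)c(OC)c1)c1cc(/C=C/c2cc(OCc3ccccc3)cc(OCc3ccccc3)c2)cc(OC)c1OCc1ccccc1 | intermediate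
14 | 2-{(2S)-2-[2-(benzyloxy)-5-{(E)-2-[3,5-bis(benzyloxy)phenyl]ethenyl}-3-methoxyphenyl]-2-[4-(benzyloxy)-3-methoxyphenyl]-1-(2,4-dihydroxyphenyl)ethyl}isoindoline-1,3-dione (not isolated) | O=C1c2ccccc2C(=O)N1C(c1ccc(O)cc1O)[C@@H](c1ccc(OCc2ccccc2)c(OC)c1)c1cc(/C=C/c2cc(OCc3ccccc3)cc(OCc3ccccc3)c2)cc(OC)c1OCc1ccccc1 | intermediate
15 | 4-{(2S)-2-[2-(benzyloxy)-5-{(E)-2-[3,5-bis(benzyloxy)phenyl]ethenyl}-3-methoxyphenyl]-2-[4-(benzyloxy)-3-methoxyphenyl]ethylidene}-3-hydroxycyclohexa-2,5-dien-1-one (quinone methide, not isolated) | O=C1C=CC(=C[C@@H](c2ccc(OCc3ccccc3)c(OC)c2)c2cc(/C=C/c3cc(OCc4ccccc4)cc(OCc4ccccc4)c3)cc(OC)c2OCc2ccccc2)C(O)=C1 | intermediate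
16 | 4-{(2S)-2-[2-(benzyloxy)-5-{(E)-2-[3,5-bis(benzyloxy)phenyl]ethenyl}-3-methoxyphenyl]-2-[4-(benzyloxy)-3-methoxyphenyl]ethyl}benzene-1,3-diol | Oc1ccc(C[C@@H](c2ccc(OCc3ccccc3)c(OC)c2)c2cc(/C=C/c3cc(OCc4ccccc4)cc(OCc4ccccc4)c3)cc(OC)c2OCc2ccccc2)c(O)c1 | intermediate
17 | 4-[(2S)-2-{5-[(E)-2-(3,5-dihydroxyphenyl)ethenyl]-2-hydroxy-3-methoxyphenyl}-2-(4-hydroxy-3-methoxyphenyl)ethyl]benzene-1,3-diol | COc1cc([C@H](Cc2ccc(O)cc2O)c2cc(/C=C/c3cc(O)cc(O)c3)cc(OC)c2O)ccc1O | target

**Step count and risks**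

Total step count: 10 (four one-step building-block preparations, six steps on the main line).
Longest linear sequence: 7 steps (1, 5, 6, 7, 8, 9, 10).

The three steps most likely to fail:

Step 6 (proposed new arylation). The free acid may not cyclopalladate at the benzylic methylene, or the α-centre may epimerise first. The fallback uses known auxiliary-directed chemistry. It sets out from 10: the acid chloride ((COCl)2, cat. DMF) is coupled with 8-aminoquinoline to give (2S)-3-[2-(benzyloxy)-5-formyl-3-methoxyphenyl]-2-(1,3-dioxoisoindolin-2-yl)-N-(quinolin-8-yl)propanamide F6. Pd(OAc)2/AgOAc arylation with 4 (tert-amyl alcohol, 110 °C, anti-selective through the same trans-palladacycle) gives the (2S,3S)-diaryl quinolinyl amide F7. BF3·OEt2 in MeOH (100 °C) cleaves the auxiliary to the methyl ester F8, and LiI (EtOAc, reflux) returns the route at 11.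

Step 5. The ortho-benzyloxy iodide 2 may be too hindered for the carboxylate-directed C–H arylation. The fallback makes the same bond by Negishi coupling instead of C–H activation. It sets out from 2: bought methyl N-(tert-butoxycarbonyl)-3-iodo-L-alaninate F1 (from L-serine) is converted with activated zinc in DMF into the organozinc iodide F2, which couples with 2 (Pd2(dba)3, SPhos) to give methyl (2S)-3-[2-(benzyloxy)-5-formyl-3-methoxyphenyl]-2-[(tert-butoxycarbonyl)amino]propanoate F3. TFA gives the ammonium trifluoroacetate F4, N-(ethoxycarbonyl)phthalimide/NaHCO3 gives the phthalimido methyl ester F5, and LiI (EtOAc, reflux) returns the route at 10.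

Step 7. The hindered, electron-rich bromide 6 may add to nickel too slowly, so that protodecarboxylation dominates. The fallback generates the radical from a redox-active ester and couples thermally. It sets out from 11: N-hydroxyphthalimide/DIC gives the 1,3-dioxoisoindolin-2-yl ester F9; 6 is converted (n-BuLi, −78 °C, then ZnCl2) into [2,4-bis(methoxymethoxy)phenyl]zinc chloride F10; NiCl2(dme)/dtbbpy-catalysed decarboxylative Negishi coupling (THF/DMF, 25 °C) returns the route at 12.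

**Further compounds**

F1 | step 5 | methyl N-(tert-butoxycarbonyl)-3-iodo-L-alaninate (bought) | COC(=O)[C@H](CI)NC(=O)OC(C)(C)C
F2 | step 5 | [(2R)-2-[(tert-butoxycarbonyl)amino]-3-methoxy-3-oxopropyl]zinc iodide | COC(=O)[C@H](C[Zn]I)NC(=O)OC(C)(C)C
F3 | step 5 | methyl (2S)-3-[2-(benzyloxy)-5-formyl-3-methoxyphenyl]-2-[(tert-butoxycarbonyl)amino]propanoate | COC(=O)[C@H](Cc1cc(C=O)cc(OC)c1OCc1ccccc1)NC(=O)OC(C)(C)C
F4 | step 5 | methyl (2S)-2-ammonio-3-[2-(benzyloxy)-5-formyl-3-methoxyphenyl]propanoate trifluoroacetate | COC(=O)[C@H](Cc1cc(C=O)cc(OC)c1OCc1ccccc1)[NH3+].[O-]C(=O)C(F)(F)F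
F5 | step 5 | methyl (2S)-3-[2-(benzyloxy)-5-formyl-3-methoxyphenyl]-2-(1,3-dioxoisoindolin-2-yl)propanoate | COC(=O)[C@H](Cc1cc(C=O)cc(OC)c1OCc1ccccc1)N1C(=O)c2ccccc2C1=O
F6 | step 6 | (2S)-3-[2-(benzyloxy)-5-formyl-3-methoxyphenyl]-2-(1,3-dioxoisoindolin-2-yl)-N-(quinolin-8-yl)propanamide | O=C(Nc1cccc2cccnc12)[C@H](Cc1cc(C=O)cc(OC)c1OCc1ccccc1)N1C(=O)c2ccccc2C1=O
F7 | step 6 | (2S,3S)-3-[2-(benzyloxy)-5-formyl-3-methoxyphenyl]-3-[4-(benzyloxy)-3-methoxyphenyl]-2-(1,3-dioxoisoindolin-2-yl)-N-(quinolin-8-yl)propanamide | O=C(Nc1cccc2cccnc12)[C@@H](N1C(=O)c2ccccc2C1=O)[C@@H](c1ccc(OCc2ccccc2)c(OC)c1)c1cc(C=O)cc(OC)c1OCc1ccccc1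
F8 | step 6 | methyl (2S,3S)-3-[2-(benzyloxy)-5-formyl-3-methoxyphenyl]-3-[4-(benzyloxy)-3-methoxyphenyl]-2-(1,3-dioxoisoindolin-2-yl)propanoate | COC(=O)[C@@H](N1C(=O)c2ccccc2C1=O)[C@@H](c1ccc(OCc2ccccc2)c(OC)c1)c1cc(C=O)cc(OC)c1OCc1ccccc1
F9 | step 7 | 1,3-dioxoisoindolin-2-yl (2S,3S)-3-[2-(benzyloxy)-5-formyl-3-methoxyphenyl]-3-[4-(benzyloxy)-3-methoxyphenyl]-2-(1,3-dioxoisoindolin-2-yl)propanoate | O=C(ON1C(=O)c2ccccc2C1=O)[C@@H](N1C(=O)c2ccccc2C1=O)[C@@H](c1ccc(OCc2ccccc2)c(OC)c1)c1cc(C=O)cc(OC)c1OCc1ccccc1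
F10 | step 7 | [2,4-bis(methoxymethoxy)phenyl]zinc chloride | COCOc1ccc([Zn]Cl)c(OCOC)c1
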